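**Retrosynthetic overview**
1. The target is read as three flavan units: upper U (2S,3S,4R), middle M (2R,3R,4S), lower L (2S,3S,4R; a 3,4-trans diol), joined C4(U)→C8(M) and C4(M)→C8(L), both 3,4-cis. Last operations: C4–OH of L by DDQ/H2O, then removal of all benzyl ethers.
2. U–M bond: aryllithium at C8 of the M–L dimer plus the 4-ketone of U, then ionic deoxygenation (gives 3,4-cis).
3. M pyran ring and M–L bond in one operation: 8-lithio-L adds to an auronol methyl ketal; the furanone ring (O1, C3, C4, C4a, C8a) is enlarged by C2 through an o-quinone methide and oxa-6π closure (auronol → flavonoid, biomimetic). A dynamic-kinetic hydrogenation then sets C2, C3, C4 of M all-cis.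
4. Enabling feature: C4 of M sits on the 5,7-dioxygenated A ring ortho to C8a–O1, so a C4 cation is the o-quinone methide O1=C8a–C4a=C4, and C3 carries oxygen next to the benzylic C2–H.
5. All units come from one chalcone; ring order: pyran of L/U (step 2), furanone of the M precursor (step 10), pyran of M by ring enlargement (step 13).

Key step: step 13

**Remarks**
- Compounds 1 and 2 are taken as catalogue chemicals. Bn = benzyl. ArL = (2S,3S)-3,5,7-tris(benzyloxy)-2-[4-(benzyloxy)phenyl]chroman-8-yl.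
- The catalyst enantiomer named in step 5 is the one expected to give the (3S)-carbinol; its sense is to be confirmed on 9, and step 14 is written for whichever enantiomer of the complex gives 23.
- CIP descriptors at C4 of the middle unit change with the C8 substituent (H, Br, C) and with the oxidation state of the lower unit; the geometry (all-cis) is the same throughout.

**Step 1**
Reactants: 1 1-[2,4-bis(benzyloxy)-6-hydroxyphenyl]ethan-1-one; 2 4-(benzyloxy)benzaldehyde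
Product: 3 (E)-1-[2,4-bis(benzyloxy)-6-hydroxyphenyl]-3-[4-(benzyloxy)phenyl]prop-2-en-1-one
Conditions: KOH (50% aq.), EtOH, rt
Reagents that add atoms: none
Why: Claisen–Schmidt aldol condensation of a methyl ketone with a non-enolisable aldehyde should give the (E)-chalcone; no stereocentre is formed.

**Step 2**
Reactants: 3 chalcone
Product: 5 rac-5,7-bis(benzyloxy)-2-[4-(benzyloxy)phenyl]-2H-chromene, via allylic alcohol 4 (not isolated)
Conditions: NaBH4, THF/EtOH, 0 °C → reflux; then AcOH, rt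
Reagents that add atoms: none
Why: Reductive cyclisation of a 2'-hydroxychalcone: 1,2-reduction gives the allylic alcohol, which ionises readily and is closed by the phenol at the aryl-bearing allyl terminus (6-membered ring); C2 is racemic and is corrected in steps 4–5.

**Step 3**
Reactants: 5 flav-3-ene
Product: 7 rac-(2R*,3S*)-5,7-bis(benzyloxy)-2-[4-(benzyloxy)phenyl]chroman-3-ol, via alkylborane 6 (not isolated)
Conditions: BH3·THF, THF, 0 °C → rt; then NaOH, H2O2, 0 °C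
Reagents that add atoms: hydrogen peroxide, OO
Why: Brown hydroboration–oxidation of the styrene-type C3=C4 bond places boron on C3 anti to the C2 aryl, and retentive oxidation should give the 2,3-trans alcohol as the racemate.

**Step 4**
Reactants: 7 rac-trans-flavan-3-ol
Product: 8 rac-5,7-bis(benzyloxy)-2-[4-(benzyloxy)phenyl]chroman-3-one
Conditions: Dess–Martin periodinane, CH2Cl2, rt
Reagents that add atoms: none
Why: Dess–Martin oxidation of the secondary alcohol removes the C3 centre and makes C2 enolisable, which the next step needs.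

**Step 5**
Reactants: 8 rac-flavan-3-one
Product: 9 (2S,3S)-5,7-bis(benzyloxy)-2-[4-(benzyloxy)phenyl]chroman-3-ol
Conditions: RuCl2[(S)-Xyl-SDP][(R,R)-DPEN] (1 mol %), KOtBu (cat.), H2 (50 atm), iPrOH/toluene, rt
Reagents that add atoms: none
Why: Noyori-type Ru/diphosphine/diamine hydrogenation of an α-aryl cyclic ketone with dynamic kinetic resolution: base racemises C2 through the enolate, and the catalyst should reduce one enantiomer from the face anti to the aryl group, giving the 2,3-cis alcohol with catalyst-controlled absolute configuration.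

**Step 6**
Reactants: 9 (2S,3S)-cis-flavan-3-ol
Product: 10 (2S,3S)-3,5,7-tris(benzyloxy)-2-[4-(benzyloxy)phenyl]chromane
Conditions: NaH, BnBr, Bu4NI (cat.), DMF, 0 °C → rt
Reagents that add atoms: benzyl bromide, BrCc1ccccc1
Why: Williamson etherification of the secondary alkoxide; no stereocentre is touched.

**Step 7**
Reactants: 10 tetra-O-benzyl flavan
Product: 11 (2S,3S)-3,5,7-tris(benzyloxy)-2-[4-(benzyloxy)phenyl]-8-bromochromane
Conditions: NBS, CH2Cl2, −78 → 0 °C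
Reagents that add atoms: N-bromosuccinimide, O=C1CCC(=O)N1Br
Why: Electrophilic aromatic bromination should occur at C8, which is activated by three oxygens and less hindered than C6 (flanked by two benzyloxy groups).

**Step 8**
Reactants: 10 tetra-O-benzyl flavan
Product: 12 (2S,3S,4R)-3,5,7-tris(benzyloxy)-2-[4-(benzyloxy)phenyl]chroman-4-ol
Conditions: DDQ, CH2Cl2/H2O (20:1), rt
Reagents that add atoms: water, O
Why: DDQ benzylic oxidation by hydride abstraction to the A-ring-stabilised C4 cation; water should add anti to the 2-aryl and 3-benzyloxy groups (3,4-trans).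

**Step 9**
Reactants: 12 flavan-4-ol
Product: 13 (2S,3R)-3,5,7-tris(benzyloxy)-2-[4-(benzyloxy)phenyl]chroman-4-one (2,3-cis)
Conditions: Dess–Martin periodinane, CH2Cl2, 0 °C → rt
Reagents that add atoms: none
Why: Dess–Martin oxidation of the benzylic alcohol under non-basic conditions, which should leave the α-benzyloxy centre C3 and C2 unepimerised.

**Step 10**
Reactants: 3 chalcone
Product: 14 (Z)-4,6-bis(benzyloxy)-2-[4-(benzyloxy)benzylidene]benzofuran-3(2H)-one
Conditions: Hg(OAc)2, pyridine, 110 °C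
Reagents that add atoms: none
Why: Mercury(II)-mediated oxidative cyclisation of a 2'-hydroxychalcone (5-exo oxymercuration at the α-carbon, then dehydromercuration) should give the thermodynamic (Z)-aurone.

**Step 11**
Reactants: 14 aurone
Product: 16 rac-4,6-bis(benzyloxy)-2-[4-(benzyloxy)benzyl]-2-hydroxybenzofuran-3(2H)-one, via hydroperoxide 15 (not isolated)
Conditions: Mn(dpm)3 (5 mol %), PhSiH3, O2 (1 atm), iPrOH/CH2Cl2, 0 °C; then P(OEt)3
Reagents that add atoms: dioxygen, O=O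
Why: Mukaiyama-type reductive α-hydroxylation of an enone: hydrogen-atom transfer to the benzylidene carbon gives the captodative C2 radical, which is trapped by O2, and the phosphite reduces the hydroperoxide; the new centre is racemic and is erased in step 13.

**Step 12**
Reactants: 16 auronol
Product: 17 rac-4,6-bis(benzyloxy)-2-[4-(benzyloxy)benzyl]-2-methoxybenzofuran-3(2H)-one
Conditions: MeOTf, 2,6-di-tert-butyl-4-methylpyridine, CH2Cl2, 0 °C → rt
Reagents that add atoms: methyl trifluoromethanesulfonate, COS(=O)(=O)C(F)(F)F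
Why: O-Methylation of the tertiary hemiketal hydroxyl under neutral conditions locks the ring form and removes the acidic proton, avoiding the acid-promoted dehydration back to the aurone.

**Step 13**
Reactants: 11 8-bromo flavan; 17 auronol methyl ketal
Product: 22 5,7-bis(benzyloxy)-2-[4-(benzyloxy)phenyl]-4-ArL-chroman-3-one (mixture of C2/C4 epimers), via aryllithium 18 (not isolated), via lithium alkoxide adduct 19 (not isolated), via o-quinone methide 20 (not isolated), via 3-methoxy-2H-chromene 21 (not isolated)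
Conditions: 11, t-BuLi (2 equiv), THF, −78 °C; then 17, −78 → −40 °C; then TFA, CH2Cl2, −78 → 0 °C; then 1 M HCl, THF, rt
Reagents that add atoms: water, O
Why: Proposed new method: Br/Li exchange gives aryllithium 18, which adds to the non-enolisable ketone of 17 (the later C4; close precedent: addition of 8-lithioflavans to hindered flavan-4-ones), and acid ionises the bis-aryl carbinol 19 to a cation that is an O1-stabilised o-quinone methide, so the methoxy lone pair pushes open the O1–C3 bond of the five-membered ring and loss of the acidic benzylic C2 proton gives 20. The 1-oxatriene 20 (O1=C8a–C4a=C4–C3=C2) should close by a thermal disrotatory oxa-6π electrocyclisation (O1–C2 bond, driven by re-aromatisation) to the 2H-chromene 21, so that the furanone ring (O1, C3, C4, C4a, C8a) is enlarged by C2 to the pyran ring, and hydrolysis of the enol ether gives ketone 22. The closest known reactions are the valence isomerisation of benzofuran epoxides to o-quinone methides, the oxa-6π closure of vinyl o-quinone methides to 2H-chromenes, and the biogenetic auronol/dihydroflavonol interconversion. C2 and C4 are formed without control on purpose, because both are enolisable in 22 and are set in step 14, while the two stereocentres of 19 are erased. The selectivities needed are carbinol ionisation before ketal ionisation (secured by the two trioxygenated aryl groups on C4) and fragmentation with proton loss before a 1,2-benzyl shift to a benzofuran-2(3H)-one (secured by the ketal oxygen lone pair and the acidity of the C2 protons in the oxocarbenium ion); only O1–C2 closure restores the aromatic A ring.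

**Step 14**
Reactants: 22 2,4-diarylchroman-3-one
Product: 23 (2R,3R,4S)-5,7-bis(benzyloxy)-2-[4-(benzyloxy)phenyl]-4-ArL-chroman-3-ol (2,3-cis-3,4-cis)
Conditions: RuCl2(Xyl-SDP)(DPEN) (2 mol %, matched ligand pair, as the enantiomer that gives 23), KOtBu (cat.), H2 (50 atm), iPrOH/toluene, 30 °C
Reagents that add atoms: none
Why: Ru-catalysed asymmetric hydrogenation with dynamic kinetic resolution of an α,α'-disubstituted cyclic ketone: both C2 and C4 epimerise through the enolates, and the catalyst should reduce the (2R,4S)-cis ketone from the face anti to both aryl groups, funnelling four stereoisomers into the all-cis alcohol under catalyst control.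

**Step 15**
Reactants: 23 M–L dimer alcohol
Product: 24 (2R,3R,4R)-5,7-bis(benzyloxy)-2-[4-(benzyloxy)phenyl]-8-bromo-4-ArL-chroman-3-ol (same geometry as 23)
Conditions: NBS (1.0 equiv), CH2Cl2, −78 → −20 °C
Reagents that add atoms: N-bromosuccinimide, O=C1CCC(=O)N1Br
Why: Electrophilic aromatic bromination; of the three free A-ring positions only C8 of the middle unit is of the reactive C8 type, whereas both C6 positions lie between two benzyloxy groups.

**Step 16**
Reactants: 24 bromo dimer; 13 flavan-4-one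
Product: 26 tertiary carbinol: unit U (2S,3R,4R)-3,5,7-tris(benzyloxy)-2-[4-(benzyloxy)phenyl]-4-hydroxychroman-4-yl attached through C4 to C8 of the debrominated 24 skeleton, via dilithio species 25 (not isolated)
Conditions: 24, t-BuLi (3.1 equiv), THF, −78 °C; then 13, −78 → −20 °C; then H2O
Reagents that add atoms: none
Why: Deprotonation of the 3-OH and Br/Li exchange give an aryllithium that adds 1,2 to the flavan-4-one, the reaction type precedented for 4→8-linked flavan dimers; the carbinol configuration (drawn with aryl anti to the 3-benzyloxy group) is removed in the next step.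

**Step 17**
Reactants: 26 tertiary carbinol
Product: 27 protected trimer: U (2S,3S,4R; 3,5,7,4'-tetra-O-benzyl)-(4→8)-M (2R,3R,4R; 5,7,4'-tri-O-benzyl, 3-OH)-(4→8)-L (2S,3S; tetra-O-benzyl)
Conditions: Bu3SnH, TFA, CH2Cl2, 0 °C
Reagents that add atoms: none
Why: Ionic deoxygenation of the bis-benzylic tertiary alcohol: TFA gives the C4 cation and Bu3SnH should deliver hydride anti to the 2-aryl and 3-benzyloxy groups, leaving the C4 aryl cis to both (2,3-cis-3,4-cis), as precedented for 3,4-cis 4→8 flavan dimers.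

**Step 18**
Reactants: 27 protected trimer
Product: 28 protected trimer 4-ol: as 27 with (4R)-OH on the lower unit (L 2S,3S,4R; M now 2R,3R,4S by CIP)
Conditions: DDQ, CH2Cl2/H2O (20:1), rt
Reagents that add atoms: water, O
Why: DDQ benzylic oxidation should select the only benzylic methylene (C4 of the terminal unit), the two interflavan methines being sterically shielded; water adds to the cation anti to the 2-aryl and 3-benzyloxy groups (3,4-trans).

**Step 19**
Reactants: 28 protected trimer 4-ol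
Product: 29 CNP0159291.1
Conditions: H2 (1 atm), Pd(OH)2/C, THF/MeOH/H2O, rt, neutral, short contact time
Reagents that add atoms: none
Why: Hydrogenolysis of the eleven benzyl ethers over Pearlman's catalyst touches no stereocentre; neutral medium and short time are chosen to keep the benzylic 4-hydroxyl.

**Compound list**
1 | 1-[2,4-bis(benzyloxy)-6-hydroxyphenyl]ethan-1-one | CC(=O)c1c(O)cc(OCc2ccccc2)cc1OCc1ccccc1 | starting material
2 | 4-(benzyloxy)benzaldehyde | O=Cc1ccc(OCc2ccccc2)cc1 | starting material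
3 | (E)-chalcone | O=C(/C=C/c1ccc(OCc2ccccc2)cc1)c1c(O)cc(OCc2ccccc2)cc1OCc1ccccc1 | intermediate
4 | rac-(E)-3,5-bis(benzyloxy)-2-{3-[4-(benzyloxy)phenyl]-1-hydroxyprop-2-en-1-yl}phenol | OC(/C=C/c1ccc(OCc2ccccc2)cc1)c1c(O)cc(OCc2ccccc2)cc1OCc1ccccc1 | intermediate (not isolated)
5 | rac-5,7-bis(benzyloxy)-2-[4-(benzyloxy)phenyl]-2H-chromene | C1=CC(c2ccc(OCc3ccccc3)cc2)Oc2cc(OCc3ccccc3)cc(OCc3ccccc3)c21 | intermediate
6 | rac-trans-{5,7-bis(benzyloxy)-2-[4-(benzyloxy)phenyl]chroman-3-yl}borane (one enantiomer drawn) | [C@H]1(c2ccc(OCc3ccccc3)cc2)Oc2cc(OCc3ccccc3)cc(OCc3ccccc3)c2C[C@@H]1B | intermediate (not isolated)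
7 | rac-(2R*,3S*)-5,7-bis(benzyloxy)-2-[4-(benzyloxy)phenyl]chroman-3-ol (one enantiomer drawn) | [C@H]1(c2ccc(OCc3ccccc3)cc2)Oc2cc(OCc3ccccc3)cc(OCc3ccccc3)c2C[C@@H]1O | intermediate
8 | rac-5,7-bis(benzyloxy)-2-[4-(benzyloxy)phenyl]chroman-3-one | O=C1Cc2c(OCc3ccccc3)cc(OCc3ccccc3)cc2OC1c1ccc(OCc2ccccc2)cc1 | intermediate
9 | (2S,3S)-5,7-bis(benzyloxy)-2-[4-(benzyloxy)phenyl]chroman-3-ol | [C@@H]1(c2ccc(OCc3ccccc3)cc2)Oc2cc(OCc3ccccc3)cc(OCc3ccccc3)c2C[C@@H]1O | intermediate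
10 | (2S,3S)-3,5,7-tris(benzyloxy)-2-[4-(benzyloxy)phenyl]chromane | [C@@H]1(c2ccc(OCc3ccccc3)cc2)Oc2cc(OCc3ccccc3)cc(OCc3ccccc3)c2C[C@@H]1OCc1ccccc1 | intermediate
11 | (2S,3S)-3,5,7-tris(benzyloxy)-2-[4-(benzyloxy)phenyl]-8-bromochromane | [C@@H]1(c2ccc(OCc3ccccc3)cc2)Oc2c(Br)c(OCc3ccccc3)cc(OCc3ccccc3)c2C[C@@H]1OCc1ccccc1 | intermediate
12 | (2S,3S,4R)-3,5,7-tris(benzyloxy)-2-[4-(benzyloxy)phenyl]chroman-4-ol | [C@@H]1(c2ccc(OCc3ccccc3)cc2)Oc2cc(OCc3ccccc3)cc(OCc3ccccc3)c2[C@@H](O)[C@@H]1OCc1ccccc1 | intermediate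
13 | (2S,3R)-3,5,7-tris(benzyloxy)-2-[4-(benzyloxy)phenyl]chroman-4-one | [C@@H]1(c2ccc(OCc3ccccc3)cc2)Oc2cc(OCc3ccccc3)cc(OCc3ccccc3)c2C(=O)[C@@H]1OCc1ccccc1 | intermediate
14 | (Z)-4,6-bis(benzyloxy)-2-[4-(benzyloxy)benzylidene]benzofuran-3(2H)-one | O=C1c2c(OCc3ccccc3)cc(OCc3ccccc3)cc2O/C1=C\c1ccc(OCc2ccccc2)cc1 | intermediate
15 | rac-4,6-bis(benzyloxy)-2-[4-(benzyloxy)benzyl]-2-hydroperoxybenzofuran-3(2H)-one | O=C1c2c(OCc3ccccc3)cc(OCc3ccccc3)cc2OC1(OO)Cc1ccc(OCc2ccccc2)cc1 | intermediate (not isolated)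
16 | rac-4,6-bis(benzyloxy)-2-[4-(benzyloxy)benzyl]-2-hydroxybenzofuran-3(2H)-one | O=C1c2c(OCc3ccccc3)cc(OCc3ccccc3)cc2OC1(O)Cc1ccc(OCc2ccccc2)cc1 | intermediate
17 | rac-4,6-bis(benzyloxy)-2-[4-(benzyloxy)benzyl]-2-methoxybenzofuran-3(2H)-one | O=C1c2c(OCc3ccccc3)cc(OCc3ccccc3)cc2OC1(OC)Cc1ccc(OCc2ccccc2)cc1 | intermediate
18 | [(2S,3S)-3,5,7-tris(benzyloxy)-2-(4-benzyloxyphenyl)chroman-8-yl]lithium | [C@@H]1(c2ccc(OCc3ccccc3)cc2)Oc2c([Li])c(OCc3ccccc3)cc(OCc3ccccc3)c2C[C@@H]1OCc1ccccc1 | intermediate (not isolated)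
19 | lithium 4,6-bis(benzyloxy)-2-[4-(benzyloxy)benzyl]-2-methoxy-3-ArL-2,3-dihydrobenzofuran-3-olate (mixture at C2/C3 of the furan ring) | [Li]OC1(c2c(OCc3ccccc3)cc(OCc3ccccc3)c3c2O[C@@H](c2ccc(OCc4ccccc4)cc2)[C@@H](OCc2ccccc2)C3)c2c(OCc3ccccc3)cc(OCc3ccccc3)cc2OC1(OC)Cc1ccc(OCc2ccccc2)cc1 | intermediate (not isolated)
20 | (Z)-3,5-bis(benzyloxy)-6-{1-ArL-3-[4-(benzyloxy)phenyl]-2-methoxyprop-2-en-1-ylidene}cyclohexa-2,4-dien-1-one (enol ether geometry not defined) | O=C1C=C(OCc2ccccc2)C=C(OCc2ccccc2)/C1=C(\c1c(OCc2ccccc2)cc(OCc2ccccc2)c2c1O[C@@H](c1ccc(OCc3ccccc3)cc1)[C@@H](OCc1ccccc1)C2)C(OC)=Cc1ccc(OCc2ccccc2)cc1 | intermediate (not isolated)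
21 | 5,7-bis(benzyloxy)-2-[4-(benzyloxy)phenyl]-3-methoxy-4-ArL-2H-chromene (C2 epimers) | COC1=C(c2c(OCc3ccccc3)cc(OCc3ccccc3)c3c2O[C@@H](c2ccc(OCc4ccccc4)cc2)[C@@H](OCc2ccccc2)C3)c2c(OCc3ccccc3)cc(OCc3ccccc3)cc2OC1c1ccc(OCc2ccccc2)cc1 | intermediate (not isolated)
22 | 5,7-bis(benzyloxy)-2-[4-(benzyloxy)phenyl]-4-ArL-chroman-3-one (C2/C4 epimers) | O=C1C(c2ccc(OCc3ccccc3)cc2)Oc2cc(OCc3ccccc3)cc(OCc3ccccc3)c2C1c1c(OCc2ccccc2)cc(OCc2ccccc2)c2c1O[C@@H](c1ccc(OCc3ccccc3)cc1)[C@@H](OCc1ccccc1)C2 | intermediate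
23 | (2R,3R,4S)-5,7-bis(benzyloxy)-2-[4-(benzyloxy)phenyl]-4-ArL-chroman-3-ol | [C@H]1(c2ccc(OCc3ccccc3)cc2)Oc2cc(OCc3ccccc3)cc(OCc3ccccc3)c2[C@@H](c2c(OCc3ccccc3)cc(OCc3ccccc3)c3c2O[C@@H](c2ccc(OCc4ccccc4)cc2)[C@@H](OCc2ccccc2)C3)[C@H]1O | intermediate
24 | (2R,3R,4R)-5,7-bis(benzyloxy)-2-[4-(benzyloxy)phenyl]-8-bromo-4-ArL-chroman-3-ol | [C@H]1(c2ccc(OCc3ccccc3)cc2)Oc2c(Br)c(OCc3ccccc3)cc(OCc3ccccc3)c2[C@@H](c2c(OCc3ccccc3)cc(OCc3ccccc3)c3c2O[C@@H](c2ccc(OCc4ccccc4)cc2)[C@@H](OCc2ccccc2)C3)[C@H]1O | intermediate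
25 | 8-lithio-3-O-lithio derivative of debrominated 24 | [C@H]1(c2ccc(OCc3ccccc3)cc2)Oc2c([Li])c(OCc3ccccc3)cc(OCc3ccccc3)c2[C@@H](c2c(OCc3ccccc3)cc(OCc3ccccc3)c3c2O[C@@H](c2ccc(OCc4ccccc4)cc2)[C@@H](OCc2ccccc2)C3)[C@H]1O[Li] | intermediate (not isolated)
26 | tertiary carbinol, U (2S,3R,4R)-4-hydroxy unit on C8 of M (2R,3R,4R), L (2S,3S) | [C@H]1(c2ccc(OCc3ccccc3)cc2)Oc2c([C@]5(O)c6c(OCc7ccccc7)cc(OCc7ccccc7)cc6O[C@@H](c6ccc(OCc7ccccc7)cc6)[C@H]5OCc5ccccc5)c(OCc3ccccc3)cc(OCc3ccccc3)c2[C@@H](c2c(OCc3ccccc3)cc(OCc3ccccc3)c3c2O[C@@H](c2ccc(OCc4ccccc4)cc2)[C@@H](OCc2ccccc2)C3)[C@H]1O | intermediate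
27 | protected trimer, U (2S,3S,4R), M (2R,3R,4R), L (2S,3S), eleven benzyl ethers, M 3-OH free | [C@H]1(c2ccc(OCc3ccccc3)cc2)Oc2c([C@H]5c6c(OCc7ccccc7)cc(OCc7ccccc7)cc6O[C@@H](c6ccc(OCc7ccccc7)cc6)[C@H]5OCc5ccccc5)c(OCc3ccccc3)cc(OCc3ccccc3)c2[C@@H](c2c(OCc3ccccc3)cc(OCc3ccccc3)c3c2O[C@@H](c2ccc(OCc4ccccc4)cc2)[C@@H](OCc2ccccc2)C3)[C@H]1O | intermediate
28 | protected trimer 4-ol, U (2S,3S,4R), M (2R,3R,4S), L (2S,3S,4R) | [C@H]1(c2ccc(OCc3ccccc3)cc2)Oc2c([C@H]5c6c(OCc7ccccc7)cc(OCc7ccccc7)cc6O[C@@H](c6ccc(OCc7ccccc7)cc6)[C@H]5OCc5ccccc5)c(OCc3ccccc3)cc(OCc3ccccc3)c2[C@@H](c2c(OCc3ccccc3)cc(OCc3ccccc3)c3c2O[C@@H](c2ccc(OCc4ccccc4)cc2)[C@@H](OCc2ccccc2)[C@@H]3O)[C@H]1O | intermediate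
29 | CNP0159291.1, (2S,3S,4R)-2-(4-hydroxyphenyl)-8-{(2R,3R,4S)-3,5,7-trihydroxy-2-(4-hydroxyphenyl)-8-[(2S,3S,4R)-3,5,7-trihydroxy-2-(4-hydroxyphenyl)chroman-4-yl]chroman-4-yl}chromane-3,4,5,7-tetrol | Oc1ccc([C@H]2Oc3c(c(O)cc(O)c3[C@H]3c4c(O)cc(O)cc4O[C@@H](c4ccc(O)cc4)[C@H]3O)[C@@H](c3c(O)cc(O)c4c3O[C@@H](c3ccc(O)cc3)[C@@H](O)[C@@H]4O)[C@H]2O)cc1 | target

**Totals**
Total step count: 19. Longest linear sequence: 14 steps (steps 1–7, then 13–19).

**Steps most likely to fail**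

Step 13 (proposed new method). What may go wrong: slow addition of the doubly ortho-substituted aryllithium to the hindered, vinylogous-carbonate-type ketone; or diversion of the ionised adduct by a 1,2-benzyl shift or by ketal ionisation instead of fragmentation to the quinone methide. The fallback uses known chemistry, sets out from 8 and 11, bypasses steps 13 and 14, and returns at 23. Ketone 8 is hydrogenated under the step-5 conditions with the mirror-image catalyst to (2R,3R)-5,7-bis(benzyloxy)-2-[4-(benzyloxy)phenyl]chroman-3-ol F1. TBSCl/imidazole gives its 3-O-TBS ether F2. DDQ/H2O gives the 3,4-trans flavan-4-ol F3, and Dess–Martin periodinane gives the flavan-4-one F4. Aryllithium 18 (from 11 and t-BuLi) adds to F4 to give the tertiary carbinol F5. Bu3SnH/TFA delivers hydride anti to the 2-aryl and 3-silyloxy groups and gives the all-cis silylated dimer F6, and TBAF then gives 23.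

Step 14. What may go wrong: epimerisation at the congested C4 may be slower than hydrogenation, or the catalyst may not accept the di-ortho-substituted α-aryl ketone, so that diastereoselection or turnover is lost. The fallback sets out from 22 and returns at 23. Ketone 22 is equilibrated with DBU and reduced with L-Selectride at −78 °C, which attacks anti to both aryl groups and should give the two all-cis carbinols, 23 and the (2S,3S,4R)-configured middle-unit diastereomer F7. These are diastereomers through the chiral lower unit and are separated by chromatography; F7 is re-oxidised with Dess–Martin periodinane to 22 and recycled.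

Step 19. What may go wrong: hydrogenolytic cleavage of the benzylic C4–OH bond of the lower unit, which is activated by the 5,7-dioxygenated ring, during O-debenzylation. The fallback sets out from 27 and returns at 29; it inverts oxidation and deprotection through a protecting-group exchange. Hydrogenolysis of 27 (H2, Pd(OH)2/C), which has no benzylic hydroxyl, gives the dodecahydroxy trimer F8. TBSOTf/2,6-lutidine gives the dodeca-O-TBS ether F9. DDQ/H2O hydroxylates C4 of the lower unit trans to the 3-silyloxy group to give the 4-hydroxy dodeca-O-TBS ether F10, and buffered HF·pyridine gives 29.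

**Further compounds**
F1 | step 13 | (2R,3R)-5,7-bis(benzyloxy)-2-[4-(benzyloxy)phenyl]chroman-3-ol | [C@H]1(c2ccc(OCc3ccccc3)cc2)Oc2cc(OCc3ccccc3)cc(OCc3ccccc3)c2C[C@H]1O
F2 | step 13 | (2R,3R)-3-O-TBS ether of F1 | [C@H]1(c2ccc(OCc3ccccc3)cc2)Oc2cc(OCc3ccccc3)cc(OCc3ccccc3)c2C[C@H]1O[Si](C)(C)C(C)(C)C
F3 | step 13 | (2R,3R,4S)-5,7-bis(benzyloxy)-2-[4-(benzyloxy)phenyl]-3-(tert-butyldimethylsilyloxy)chroman-4-ol | [C@H]1(c2ccc(OCc3ccccc3)cc2)Oc2cc(OCc3ccccc3)cc(OCc3ccccc3)c2[C@H](O)[C@H]1O[Si](C)(C)C(C)(C)C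
F4 | step 13 | (2R,3S)-5,7-bis(benzyloxy)-2-[4-(benzyloxy)phenyl]-3-(tert-butyldimethylsilyloxy)chroman-4-one | [C@H]1(c2ccc(OCc3ccccc3)cc2)Oc2cc(OCc3ccccc3)cc(OCc3ccccc3)c2C(=O)[C@H]1O[Si](C)(C)C(C)(C)C
F5 | step 13 | (2R,3S,4S)-4-ArL-5,7-bis(benzyloxy)-2-[4-(benzyloxy)phenyl]-3-(tert-butyldimethylsilyloxy)chroman-4-ol | [C@H]1(c2ccc(OCc3ccccc3)cc2)Oc2cc(OCc3ccccc3)cc(OCc3ccccc3)c2[C@](O)(c2c(OCc3ccccc3)cc(OCc3ccccc3)c3c2O[C@@H](c2ccc(OCc4ccccc4)cc2)[C@@H](OCc2ccccc2)C3)[C@H]1O[Si](C)(C)C(C)(C)C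
F6 | step 13 | 3-O-TBS ether of 23 | [C@H]1(c2ccc(OCc3ccccc3)cc2)Oc2cc(OCc3ccccc3)cc(OCc3ccccc3)c2[C@@H](c2c(OCc3ccccc3)cc(OCc3ccccc3)c3c2O[C@@H](c2ccc(OCc4ccccc4)cc2)[C@@H](OCc2ccccc2)C3)[C@H]1O[Si](C)(C)C(C)(C)C
F7 | step 14 | (2S,3S,4R)-5,7-bis(benzyloxy)-2-[4-(benzyloxy)phenyl]-4-ArL-chroman-3-ol | [C@@H]1(c2ccc(OCc3ccccc3)cc2)Oc2cc(OCc3ccccc3)cc(OCc3ccccc3)c2[C@H](c2c(OCc3ccccc3)cc(OCc3ccccc3)c3c2O[C@@H](c2ccc(OCc4ccccc4)cc2)[C@@H](OCc2ccccc2)C3)[C@@H]1O
F8 | step 19 | 4-deoxy analogue of 29 (free dodecahydroxy trimer) | Oc1ccc([C@H]2Oc3c(c(O)cc(O)c3[C@H]3c4c(O)cc(O)cc4O[C@@H](c4ccc(O)cc4)[C@H]3O)[C@@H](c3c(O)cc(O)c4c3O[C@@H](c3ccc(O)cc3)[C@@H](O)C4)[C@H]2O)cc1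
F9 | step 19 | dodeca-O-TBS ether of F8 | CC(C)(C)[Si](C)(C)Oc1ccc([C@H]2Oc3c(c(O[Si](C)(C)C(C)(C)C)cc(O[Si](C)(C)C(C)(C)C)c3[C@H]3c4c(O[Si](C)(C)C(C)(C)C)cc(O[Si](C)(C)C(C)(C)C)cc4O[C@@H](c4ccc(O[Si](C)(C)C(C)(C)C)cc4)[C@H]3O[Si](C)(C)C(C)(C)C)[C@@H](c3c(O[Si](C)(C)C(C)(C)C)cc(O[Si](C)(C)C(C)(C)C)c4c3O[C@@H](c3ccc(O[Si](C)(C)C(C)(C)C)cc3)[C@@H](O[Si](C)(C)C(C)(C)C)C4)[C@H]2O[Si](C)(C)C(C)(C)C)cc1
F10 | step 19 | 4-hydroxy derivative of F9 (lower unit 2S,3S,4R) | CC(C)(C)[Si](C)(C)Oc1ccc([C@H]2Oc3c(c(O[Si](C)(C)C(C)(C)C)cc(O[Si](C)(C)C(C)(C)C)c3[C@H]3c4c(O[Si](C)(C)C(C)(C)C)cc(O[Si](C)(C)C(C)(C)C)cc4O[C@@H](c4ccc(O[Si](C)(C)C(C)(C)C)cc4)[C@H]3O[Si](C)(C)C(C)(C)C)[C@@H](c3c(O[Si](C)(C)C(C)(C)C)cc(O[Si](C)(C)C(C)(C)C)c4c3O[C@@H](c3ccc(O[Si](C)(C)C(C)(C)C)cc3)[C@@H](O[Si](C)(C)C(C)(C)C)[C@@H]4O)[C@H]2O[Si](C)(C)C(C)(C)C)cc1
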